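**Retrosynthetic overview**

- Target 20 comes from thioester 17 by thioester hydrolysis and MOM removal. The C3 methyl stereocentre of 17 comes from a catalyst-controlled conjugate addition of MeMgBr to the (E)-enethioate 15, the Wittig product of aldehyde 14.
- Key disconnection: the bond between furan C4 (furan numbered O1, aryl on C2) and chain C5 (chain numbered from the carboxyl carbon). C5 is a furyl-bearing methine two carbons from C3. A furyl–palladium is therefore added across C4=C5 of the Z-allylic alcohol 13, and the unsaturation is relayed to C3, which emerges as the aldehyde carbon of 14.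
- Boronic acid 9 comes from bromofuran 6 (Br–Li exchange, borylation), which comes from a C2-selective Suzuki coupling of 2,4-dibromofuran 5 with arylboronate 4, made from hydroquinone 1. Dienol 13 comes from propargyl alcohol 10 and prenyl bromide 11 (alkynyl–allyl coupling, Z-selective semi-hydrogenation).
- No ring is formed: the benzene ring (from 1) and the furan ring (from 5) are purchased and joined in step 3.

Key step: step 7

Assumption: the stabilised ylide Ph3P=CHC(O)SEt used in step 8 is taken as a purchasable reagent; otherwise it is two routine operations from bromoacetyl bromide, ethanethiol and PPh3.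
Assumption: for the two catalyst-controlled steps (7 and 9) the required alkene face is specified and the ligand antipode that serves that face is used, both antipodes of each ligand being available.

**Route**

Step 1
Reactants: 1 hydroquinone
Product: 2 1,4-bis(methoxymethoxy)benzene
Conditions: MOMCl, K2CO3, acetone, 0 °C → rt, N2
Reagents that add atoms: chloromethyl methyl ether, COCCl
Why: Williamson-type O-alkylation of both phenols by the highly electrophilic chloromethyl ether gives the bis-acetal, which masks the oxidation-prone hydroquinone and later directs ortho-lithiation.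

Step 2
Reactants: 2 1,4-bis(methoxymethoxy)benzene
Product: 4 2-[2,5-bis(methoxymethoxy)phenyl]-4,4,5,5-tetramethyl-1,3,2-dioxaborolane, via [2,5-bis(methoxymethoxy)phenyl]lithium 3 (not isolated)
Conditions: n-BuLi, TMEDA, THF, 0 °C; i-PrOBpin, −78 °C → rt; H2O
Reagents that add atoms: 2-isopropoxy-4,4,5,5-tetramethyl-1,3,2-dioxaborolane, CC(C)OB1OC(C)(C)C(C)(C)O1
Why: Directed ortho-metalation, in which the OMOM group complexes n-BuLi and directs deprotonation to an adjacent ring position (all four are equivalent), followed by trapping of the aryllithium by the isopropoxyboronate with loss of lithium isopropoxide.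

Step 3
Reactants: 4 2-[2,5-bis(methoxymethoxy)phenyl]-4,4,5,5-tetramethyl-1,3,2-dioxaborolane; 5 2,4-dibromofuran (slight excess)
Product: 6 4-bromo-2-[2,5-bis(methoxymethoxy)phenyl]furan
Conditions: Pd(PPh3)4 (cat.), Na2CO3, DME/H2O, 75 °C
Reagents that add atoms: none
Why: Suzuki–Miyaura coupling in which zerovalent palladium inserts much faster into the C2–Br bond next to the ring oxygen than into the C4–Br bond, so that with the dibromide in slight excess only C2 should be arylated.

Step 4
Reactants: 6 4-bromo-2-[2,5-bis(methoxymethoxy)phenyl]furan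
Product: 9 {5-[2,5-bis(methoxymethoxy)phenyl]furan-3-yl}boronic acid, via {5-[2,5-bis(methoxymethoxy)phenyl]furan-3-yl}lithium 7 (not isolated), via lithium triisopropoxy{5-[2,5-bis(methoxymethoxy)phenyl]furan-3-yl}borate 8 (not isolated)
Conditions: B(Oi-Pr)3, THF/toluene, −78 °C, n-BuLi added last (in situ trap); then 1 M HCl to pH 5–6, 0 °C
Reagents that add atoms: triisopropyl borate, CC(C)OB(OC(C)C)OC(C)C; water, O
Why: Bromine–lithium exchange at −78 °C is faster than deprotonation and faster than butyl addition to the borate, so the C4-lithiofuran should be trapped as the borate before it can isomerise to the C5-lithio furan, and mild hydrolysis frees the boronic acid with the MOM ethers intact.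

Step 5
Reactants: 10 propargyl alcohol; 11 prenyl bromide
Product: 12 6-methylhept-5-en-2-yn-1-ol
Conditions: CuI (cat.), K2CO3, n-Bu4NCl (cat.), DMF, rt
Reagents that add atoms: none
Why: Copper-catalysed alkynyl–allyl coupling, in which the copper acetylide formed with carbonate displaces bromide at the unhindered primary carbon of prenyl bromide (SN2 rather than SN2′ at the fully substituted terminus) and the free hydroxyl is tolerated.

Step 6
Reactants: 12 6-methylhept-5-en-2-yn-1-ol
Product: 13 (2Z)-6-methylhepta-2,5-dien-1-ol
Conditions: H2 (1 atm), Pd/CaCO3 poisoned with Pb(OAc)2, quinoline, EtOAc, rt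
Reagents that add atoms: none
Why: Lindlar semi-hydrogenation delivers H2 syn to the alkyne on the poisoned palladium surface, giving the Z alkene, and the trisubstituted alkene is not reduced under these conditions.

Step 7
Reactants: 9 {5-[2,5-bis(methoxymethoxy)phenyl]furan-3-yl}boronic acid (excess); 13 (2Z)-6-methylhepta-2,5-dien-1-ol
Product: 14 (3R)-3-{5-[2,5-bis(methoxymethoxy)phenyl]furan-3-yl}-6-methylhept-5-enal
Conditions: Pd(MeCN)2(OTs)2 (6 mol%), Cu(OTf)2 (6 mol%), 4-tert-butyl-2-[5-(trifluoromethyl)pyridin-2-yl]-4,5-dihydrooxazole (13 mol%, the antipode giving Re-face delivery at C3 of 13), 3 Å MS, DMF, O2 (1 atm), rt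
Reagents that add atoms: none
Why: Boron-to-palladium transmetalation gives a cationic furyl complex of divalent palladium on the pyridine–oxazoline, which inserts the cis-disubstituted C2=C3 alkene of 13 in a syn fashion, the furyl group going to C3 (remote from the inductively withdrawing C–O bond) and palladium to C2. β-Hydride elimination toward C1 and re-insertion then place palladium on the carbinol carbon, loss of the hydroxyl hydrogen releases aldehyde 14, and zerovalent palladium is returned to the divalent state by O2 with Cu(OTf)2 as co-catalyst. The closest known reaction type is the enantioselective redox-relay oxidative Heck arylation of acyclic Z-alkenols with arylboronic acids, applied here to a furan-3-ylboronic acid; no ring is closed. The new stereocentre (C3 of 14, chain C5 of the target) is set in the migratory insertion by the chiral ligand acting on the Z alkene, and furyl delivery to the Re face of C3 gives the R aldehyde. Site selectivity between the two alkenes rests on the much slower insertion of the trisubstituted prenyl alkene, regioselectivity on the allylic placement of the hydroxyl (strongest polarisation of the alkene), and chemoselectivity on relay toward the carbinol outrunning β-hydride elimination at C3.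

Step 8
Reactants: 14 (3R)-3-{5-[2,5-bis(methoxymethoxy)phenyl]furan-3-yl}-6-methylhept-5-enal
Product: 15 S-ethyl (2E,5S)-5-{5-[2,5-bis(methoxymethoxy)phenyl]furan-3-yl}-8-methylnona-2,7-dienethioate
Conditions: Ph3P=CHC(O)SEt, CH2Cl2, 40 °C
Reagents that add atoms: S-ethyl 2-(triphenylphosphoranylidene)ethanethioate, CCSC(=O)C=P(c1ccccc1)(c1ccccc1)c1ccccc1
Why: Wittig olefination with a carbonyl-stabilised ylide should give the E enethioate, and the stereocentre β to the aldehyde cannot epimerise (its descriptor changes from R to S only through the priority change).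

Step 9
Reactants: 15 S-ethyl (2E,5S)-5-{5-[2,5-bis(methoxymethoxy)phenyl]furan-3-yl}-8-methylnona-2,7-dienethioate
Product: 17 S-ethyl (3R,5S)-5-{5-[2,5-bis(methoxymethoxy)phenyl]furan-3-yl}-3,8-dimethylnon-7-enethioate, via bromomagnesium thioester enolate 16 (not isolated)
Conditions: MeMgBr, CuBr·SMe2 (cat.), 1-[2-(diphenylphosphino)ferrocenyl]ethyldicyclohexylphosphine (Josiphos, cat., the antipode giving Re-face delivery at C3), t-BuOMe, −75 °C; then sat. aq. NH4Cl
Reagents that add atoms: methylmagnesium bromide, C[Mg]Br
Why: Copper-catalysed asymmetric conjugate addition of a Grignard reagent to an α,β-unsaturated thioester, in which the chiral ferrocenyl diphosphine–copper complex delivers methyl to the Re face of C3 under catalyst control (as in iterative 1,3-dimethyl array syntheses), setting C3 as R irrespective of the C5 centre, while the low temperature suppresses 1,2-addition.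

Step 10
Reactants: 17 S-ethyl (3R,5S)-5-{5-[2,5-bis(methoxymethoxy)phenyl]furan-3-yl}-3,8-dimethylnon-7-enethioate
Product: 19 (3R,5S)-5-{5-[2,5-bis(methoxymethoxy)phenyl]furan-3-yl}-3,8-dimethylnon-7-enoic acid, via lithium carboxylate 18 (not isolated)
Conditions: LiOH·H2O, THF/H2O (3:1), rt, degassed; then cold 0.5 M HCl to pH 4
Reagents that add atoms: lithium hydroxide, [Li+].[OH-]
Why: Saponification of the thioester (thiolate is a good leaving group) should proceed at room temperature without touching the base-stable MOM ethers or the non-epimerisable C3 and C5 centres, and acidification only to pH 4 in the cold keeps the acetals.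

Step 11
Reactants: 19 (3R,5S)-5-{5-[2,5-bis(methoxymethoxy)phenyl]furan-3-yl}-3,8-dimethylnon-7-enoic acid
Product: 20 (3R,5S)-5-[5-(2,5-dihydroxyphenyl)furan-3-yl]-3,8-dimethylnon-7-enoic acid (CNP0531232.1)
Conditions: 2 M aq. HCl, THF, 35 °C, Ar, degassed solvents
Reagents that add atoms: none
Why: Specific-acid hydrolysis of the two aryl methoxymethyl acetals through the oxocarbenium ion (releasing formaldehyde and methanol), run in aqueous THF so that the acid is not esterified, under conditions intended to be too mild to protonate the trisubstituted alkene or open the furan, and under argon to keep the hydroquinone from oxidising.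

**Compound list**

1 | hydroquinone | Oc1ccc(O)cc1 | starting material
2 | 1,4-bis(methoxymethoxy)benzene | COCOc1ccc(OCOC)cc1 | intermediate
3 | [2,5-bis(methoxymethoxy)phenyl]lithium | COCOc1ccc(OCOC)c([Li])c1 | intermediate
4 | 2-[2,5-bis(methoxymethoxy)phenyl]-4,4,5,5-tetramethyl-1,3,2-dioxaborolane | COCOc1ccc(OCOC)c(B2OC(C)(C)C(C)(C)O2)c1 | intermediate
5 | 2,4-dibromofuran | Brc1coc(Br)c1 | starting material
6 | 4-bromo-2-[2,5-bis(methoxymethoxy)phenyl]furan | Brc1coc(-c2cc(OCOC)ccc2OCOC)c1 | intermediate
7 | {5-[2,5-bis(methoxymethoxy)phenyl]furan-3-yl}lithium | [Li]c1coc(-c2cc(OCOC)ccc2OCOC)c1 | intermediate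
8 | lithium triisopropoxy{5-[2,5-bis(methoxymethoxy)phenyl]furan-3-yl}borate | [Li+].CC(C)O[B-](OC(C)C)(OC(C)C)c1coc(-c2cc(OCOC)ccc2OCOC)c1 | intermediate
9 | {5-[2,5-bis(methoxymethoxy)phenyl]furan-3-yl}boronic acid | OB(O)c1coc(-c2cc(OCOC)ccc2OCOC)c1 | intermediate
10 | propargyl alcohol | C#CCO | starting material
11 | prenyl bromide | CC(C)=CCBr | starting material
12 | 6-methylhept-5-en-2-yn-1-ol | CC(C)=CCC#CCO | intermediate
13 | (2Z)-6-methylhepta-2,5-dien-1-ol | CC(C)=CC/C=C\CO | intermediate
14 | (3R)-3-{5-[2,5-bis(methoxymethoxy)phenyl]furan-3-yl}-6-methylhept-5-enal | CC(C)=CC[C@H](CC=O)c1coc(-c2cc(OCOC)ccc2OCOC)c1 | intermediate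
15 | S-ethyl (2E,5S)-5-{5-[2,5-bis(methoxymethoxy)phenyl]furan-3-yl}-8-methylnona-2,7-dienethioate | CC(C)=CC[C@H](C/C=C/C(=O)SCC)c1coc(-c2cc(OCOC)ccc2OCOC)c1 | intermediate
16 | bromomagnesium enolate of thioester 17 (enolate geometry unspecified) | CC(C)=CC[C@H](C[C@@H](C)C=C(O[Mg]Br)SCC)c1coc(-c2cc(OCOC)ccc2OCOC)c1 | intermediate
17 | S-ethyl (3R,5S)-5-{5-[2,5-bis(methoxymethoxy)phenyl]furan-3-yl}-3,8-dimethylnon-7-enethioate | CC(C)=CC[C@H](C[C@@H](C)CC(=O)SCC)c1coc(-c2cc(OCOC)ccc2OCOC)c1 | intermediate
18 | lithium (3R,5S)-5-{5-[2,5-bis(methoxymethoxy)phenyl]furan-3-yl}-3,8-dimethylnon-7-enoate | [Li+].CC(C)=CC[C@H](C[C@@H](C)CC(=O)[O-])c1coc(-c2cc(OCOC)ccc2OCOC)c1 | intermediate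
19 | (3R,5S)-5-{5-[2,5-bis(methoxymethoxy)phenyl]furan-3-yl}-3,8-dimethylnon-7-enoic acid | CC(C)=CC[C@H](C[C@@H](C)CC(=O)O)c1coc(-c2cc(OCOC)ccc2OCOC)c1 | intermediate
20 | (3R,5S)-5-[5-(2,5-dihydroxyphenyl)furan-3-yl]-3,8-dimethylnon-7-enoic acid | CC(C)=CC[C@H](C[C@@H](C)CC(=O)O)c1coc(-c2cc(O)ccc2O)c1 | target

**Step count**

Total: 11 steps. Longest linear sequence: 9 steps (steps 1–4, then 7–11, from hydroquinone); the dienol branch is 2 steps (5 and 6).

**Steps most likely to fail**

Step 7. Protodeboronation and oxidative homocoupling of the electron-rich furylboronic acid may outrun transmetalation and insertion. The insertion may also lose regiocontrol with so electron-rich a migrating group, β-hydride elimination at C3 may compete with the relay, and facial selectivity may fall short. The fallback makes the same furan C4–chain C5 bond by known conjugate-addition chemistry. It sets out from boronic acid 9. A rhodium-catalysed asymmetric 1,4-addition (Hayashi–Miyaura) to commercial 5,6-dihydro-2H-pyran-2-one, with [Rh(OH)(binap)]2 (the BINAP antipode that gives the S lactone) in dioxane/H2O at 40 °C, should give (4S)-4-{5-[2,5-bis(methoxymethoxy)phenyl]furan-3-yl}tetrahydro-2H-pyran-2-one F1. Reduction with i-Bu2AlH in CH2Cl2 at −78 °C should give the lactol (4S)-4-{5-[2,5-bis(methoxymethoxy)phenyl]furan-3-yl}tetrahydro-2H-pyran-2-ol F2. A Wittig reaction of the lactol with isopropylidenetriphenylphosphorane (from i-PrPPh3I and n-BuLi, THF, 0 °C → rt) should open it to (3R)-3-{5-[2,5-bis(methoxymethoxy)phenyl]furan-3-yl}-6-methylhept-5-en-1-ol F3. Oxidation with Dess–Martin periodinane (NaHCO3, CH2Cl2) comes back to the route at aldehyde 14.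

Step 11. Protonation of the trisubstituted alkene, followed by capture of the tertiary cation by furan C5 or C3 in a six-membered ring closure, may compete with acetal hydrolysis. Acid-mediated opening of the furan and air oxidation of the freed hydroquinone to the quinone are further risks. The fallback changes the order of unveiling so that the acid-labile operation is an acetal exchange under much weaker acid, with no free carboxylic acid present. It sets out from thioester 17. Catalytic anhydrous HCl in MeOH at 0 °C (the MOM groups leaving as dimethoxymethane) should give S-ethyl (3R,5S)-5-[5-(2,5-dihydroxyphenyl)furan-3-yl]-3,8-dimethylnon-7-enethioate F4. Oxygen-free saponification (LiOH, rigorously degassed THF/H2O containing Na2S2O4, then acidification to pH 3 under argon) comes back to the route at target 20.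

Step 4. After the exchange, lithium may migrate from furan C4 to the more acidic C5 or to a MOM-flanked aryl position, the aryllithium may be alkylated by the butyl bromide formed, and the boronic acid may protodeboronate during aqueous isolation. The fallback avoids organolithium chemistry and sets out from bromofuran 6. Miyaura borylation (Pd(dppf)Cl2, B2pin2, KOAc, dioxane, 85 °C) should give 2-{5-[2,5-bis(methoxymethoxy)phenyl]furan-3-yl}-4,4,5,5-tetramethyl-1,3,2-dioxaborolane F5. Oxidative removal of the pinacol (NaIO4, NH4OAc, acetone/H2O, rt) comes back to the route at boronic acid 9.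

**Further compounds**

F1 | step 7 | (4S)-4-{5-[2,5-bis(methoxymethoxy)phenyl]furan-3-yl}tetrahydro-2H-pyran-2-one | O=C1C[C@@H](c2coc(-c3cc(OCOC)ccc3OCOC)c2)CCO1
F2 | step 7 | (4S)-4-{5-[2,5-bis(methoxymethoxy)phenyl]furan-3-yl}tetrahydro-2H-pyran-2-ol (anomer mixture) | OC1C[C@@H](c2coc(-c3cc(OCOC)ccc3OCOC)c2)CCO1
F3 | step 7 | (3R)-3-{5-[2,5-bis(methoxymethoxy)phenyl]furan-3-yl}-6-methylhept-5-en-1-ol | CC(C)=CC[C@H](CCO)c1coc(-c2cc(OCOC)ccc2OCOC)c1
F4 | step 11 | S-ethyl (3R,5S)-5-[5-(2,5-dihydroxyphenyl)furan-3-yl]-3,8-dimethylnon-7-enethioate | CC(C)=CC[C@H](C[C@@H](C)CC(=O)SCC)c1coc(-c2cc(O)ccc2O)c1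
F5 | step 4 | 2-{5-[2,5-bis(methoxymethoxy)phenyl]furan-3-yl}-4,4,5,5-tetramethyl-1,3,2-dioxaborolane | CC1(C)OB(c2coc(-c3cc(OCOC)ccc3OCOC)c2)OC1(C)C
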